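**Plan**

1. Target numbering: O1, C2(=O), C3(=CH2), ring-fusion C3a, carbocycle C4–C15, C15a(–O1); OAc on C12.
2. First cut: the C3a–C4 bond of the 14-membered ring, read as a retro-SH2' allylation. The enabling feature is the allylic triad H2C=C3–C3a(H) of the alpha-methylene-gamma-butyrolactone: moving the double bond into the five-membered ring (C3=C3a) and placing PhSO2 on the former methylene carbon gives a butenolide whose beta-carbon C3a accepts a C4 radical and whose sulfone leaves to restore the methylene.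
3. Further cuts: butenolide C3=C3a (ring-closing metathesis) and O1–C2 (ester), C15a–C3a (vinylzinc addition to an enal), C12–C13 (vinylogous Mukaiyama aldol), C4–C5 (one-carbon homologation of 8-bromogeranyl acetate).
4. Forward: linear chain from geranyl acetate (C5–C12, then C4, then C13–C15a, then C3a, C3, C2); five-membered ring by metathesis; 14-membered ring last, with the sulfone helper leaving in the ring-closing event itself.
5. Stereochemistry: C12 and C15a from two catalyst-controlled additions to enals; C3a relayed from C15a in the key step (attack anti to the C15a substituent, trans fusion); 6E and 10E come with geraniol, 14E is formed in the aldol.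

Key step: step 16

Assumption: the sense of induction of the chiral catalysts in steps 7 and 11 is taken by analogy with their behaviour towards simple aldehydes; in each case the catalyst enantiomer that delivers the nucleophile to the Re face of the enal is the one meant.

**Step 1**
Reactants: 1 geranyl acetate
Product: 2 (2E,6E)-8-hydroxy-3,7-dimethylocta-2,6-dien-1-yl acetate
Conditions: SeO2 (0.1 equiv), t-BuOOH (3 equiv), salicylic acid (0.1 equiv), CH2Cl2, rt
Reagents that add atoms: tert-butyl hydroperoxide, CC(C)(C)OO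
Why: Catalytic SeO2 allylic oxidation (ene reaction then [2,3]-sigmatropic shift) should attack the (E)-methyl group of the electron-rich terminal olefin and leave the acetate-deactivated olefin alone.

**Step 2**
Reactants: 2 (2E,6E)-8-hydroxy-3,7-dimethylocta-2,6-dien-1-yl acetate
Product: 3 (2E,6E)-8-bromo-3,7-dimethylocta-2,6-dien-1-yl acetate
Conditions: CBr4, PPh3, CH2Cl2, −20 to 0 °C
Reagents that add atoms: carbon tetrabromide, BrC(Br)(Br)Br
Why: Appel bromination of the primary allylic alcohol under neutral conditions should proceed without allylic transposition or loss of olefin geometry.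

**Step 3**
Reactants: 3 (2E,6E)-8-bromo-3,7-dimethylocta-2,6-dien-1-yl acetate
Product: 6 (2E,6E)-3,7-dimethylnona-2,6-diene-1,9-diol, via alkoxysilane 4 (not isolated), via hydroxy acetate 5 (not isolated)
Conditions: (i-PrO)Me2SiCH2MgCl (1.5 equiv, from the chloride and Mg), Li2CuCl4 (3 mol %), THF, −78 to −20 °C; then 30% H2O2, KF, KHCO3, THF/MeOH, rt; then K2CO3, MeOH, rt
Reagents that add atoms: [(isopropoxydimethylsilyl)methyl]magnesium chloride, CC(C)O[Si](C)(C)C[Mg]Cl (made in the flask from (chloromethyl)isopropoxydimethylsilane, CC(C)O[Si](C)(C)CCl, and Mg); hydrogen peroxide, OO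
Why: Copper-catalysed Grignard coupling at the allylic bromide (alpha-selective with Li2CuCl4 in THF and faster than attack on the acetate at low temperature) followed by Tamao–Fleming oxidation of the C–Si bond amounts to a hydroxymethylation, and the basic methanolic medium removes the acetate in the same pot.

**Step 4**
Reactants: 6 (2E,6E)-3,7-dimethylnona-2,6-diene-1,9-diol
Product: 7 (2E,6E)-9-hydroxy-3,7-dimethylnona-2,6-dienal
Conditions: MnO2 (15 equiv), CH2Cl2, rt
Reagents that add atoms: none
Why: MnO2 oxidises only the allylic primary alcohol (selective allylic oxidation), so the homoallylic hydroxyl is kept for the next step.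

**Step 5**
Reactants: 7 (2E,6E)-9-hydroxy-3,7-dimethylnona-2,6-dienal
Product: 9 (2E,6E)-9-bromo-3,7-dimethylnona-2,6-dienal, via mesylate 8 (not isolated)
Conditions: MsCl, Et3N, CH2Cl2, 0 °C; then LiBr, acetone, rt
Reagents that add atoms: methanesulfonyl chloride, CS(=O)(=O)Cl (into intermediate 8); lithium bromide, [Li+].[Br-]
Why: Mesylation and SN2 displacement by bromide are used instead of CBr4/PPh3, which would convert the aldehyde into a dibromo-olefin.

**Step 6**
Reactants: 10 methyl 3-methylbut-2-enoate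
Product: 11 tert-butyl[(1-methoxy-3-methylbuta-1,3-dien-1-yl)oxy]dimethylsilane
Conditions: LiN(i-Pr)2 (from i-Pr2NH and n-BuLi), THF, −78 °C; then t-BuMe2SiCl, DMPU, −78 °C to rt; distillation
Reagents that add atoms: tert-butyldimethylsilyl chloride, CC(C)(C)[Si](C)(C)Cl
Why: Kinetic gamma-deprotonation of the senecioate and O-silylation give the silyl dienolate (silyl ketene acetal formation).

**Step 7**
Reactants: 9 (2E,6E)-9-bromo-3,7-dimethylnona-2,6-dienal; 11 tert-butyl[(1-methoxy-3-methylbuta-1,3-dien-1-yl)oxy]dimethylsilane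
Product: 12 methyl (2E,5R,6E,10E)-13-bromo-5-hydroxy-3,7,11-trimethyltrideca-2,6,10-trienoate
Conditions: SiCl4 (1.1 equiv), chiral 2,2'-binaphthyldiamine-derived bisphosphoramide (5 mol %, Re-face-selective enantiomer), i-Pr2NEt (10 mol %), CH2Cl2, −78 °C; sat. aq. NaHCO3
Reagents that add atoms: none
Why: Catalytic enantioselective vinylogous Mukaiyama aldol addition (Lewis-base-activated SiCl4): the dienolate should react at its gamma-carbon on the Re face of the aldehyde held in the chiral phosphoramide–silicon complex, which sets 5R, and the new C2=C3 olefin is expected to form E.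

**Step 8**
Reactants: 12 methyl (2E,5R,6E,10E)-13-bromo-5-hydroxy-3,7,11-trimethyltrideca-2,6,10-trienoate
Product: 13 (2E,5R,6E,10E)-13-bromo-3,7,11-trimethyltrideca-2,6,10-triene-1,5-diol
Conditions: i-Bu2AlH (3.5 equiv), CH2Cl2, −78 °C; aq. potassium sodium tartrate
Reagents that add atoms: none
Why: Low-temperature 1,2-reduction of the conjugated ester with i-Bu2AlH gives the allylic alcohol and should leave the primary bromide and the stereocenter untouched.

**Step 9**
Reactants: 13 (2E,5R,6E,10E)-13-bromo-3,7,11-trimethyltrideca-2,6,10-triene-1,5-diol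
Product: 14 (2E,5R,6E,10E)-13-bromo-5-hydroxy-3,7,11-trimethyltrideca-2,6,10-trienal
Conditions: TEMPO (10 mol %), PhI(OAc)2 (1.1 equiv), CH2Cl2, rt
Reagents that add atoms: none
Why: Oxoammonium oxidation (TEMPO/PhI(OAc)2) is selective for the primary over the secondary allylic alcohol, and the E-olefin keeps the C5 hydroxyl from forming a lactol.

**Step 10**
Reactants: 14 (2E,5R,6E,10E)-13-bromo-5-hydroxy-3,7,11-trimethyltrideca-2,6,10-trienal
Product: 15 (2E,5R,6E,10E)-13-bromo-3,7,11-trimethyl-1-oxotrideca-2,6,10-trien-5-yl acetate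
Conditions: Ac2O, pyridine, DMAP (5 mol %), CH2Cl2, 0 °C
Reagents that add atoms: acetic anhydride, CC(=O)OC(C)=O
Why: Acylation of the only free hydroxyl installs the acetate of the target; weak base and low temperature are chosen to avoid vinylogous elimination of the delta-acetoxy group.

**Step 11**
Reactants: 15 (2E,5R,6E,10E)-13-bromo-3,7,11-trimethyl-1-oxotrideca-2,6,10-trien-5-yl acetate
Product: 16 (3R,4E,7R,8E,12E)-15-bromo-3-hydroxy-5,9,13-trimethylpentadeca-1,4,8,12-tetraen-7-yl acetate
Conditions: Zn(CH=CH2)2 (2 equiv, from CH2=CHMgBr and ZnCl2, magnesium halides precipitated with 1,4-dioxane), (+)-3-exo-(dimethylamino)isoborneol (10 mol %), toluene, −20 to 0 °C; aq. NH4Cl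
Reagents that add atoms: divinylzinc, C=C[Zn]C=C (made in the flask from vinylmagnesium bromide, C=C[Mg]Br, and ZnCl2)
Why: Amino-alcohol-catalysed enantioselective addition of a vinylzinc reagent to an aldehyde: catalyst control should deliver the vinyl group to the Re face of the enal and set 3R, and diorganozincs do not attack the acetate or the bromide.

**Step 12**
Reactants: 16 (3R,4E,7R,8E,12E)-15-bromo-3-hydroxy-5,9,13-trimethylpentadeca-1,4,8,12-tetraen-7-yl acetate
Product: 17 (3R,4E,7R,8E,12E)-3-hydroxy-15-iodo-5,9,13-trimethylpentadeca-1,4,8,12-tetraen-7-yl acetate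
Conditions: NaI (5 equiv), acetone, 50 °C, dark
Reagents that add atoms: sodium iodide, [Na+].[I-]
Why: Finkelstein exchange driven by precipitation of NaBr gives the iodide needed for fast halogen abstraction in the key step, at a stage where no base-sensitive butenolide is present.

**Step 13**
Reactants: 18 2-(bromomethyl)prop-2-enoic acid
Product: 19 2-[(phenylsulfonyl)methyl]prop-2-enoic acid
Conditions: PhSO2Na (1.2 equiv), MeOH, rt to 50 °C; 1 M HCl
Reagents that add atoms: sodium benzenesulfinate, [Na+].[O-]S(=O)c1ccccc1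
Why: S-alkylation of the sulfinate by the allylic bromide (SN2 and SN2' give the same product) gives the allyl sulfone acid.

**Step 14**
Reactants: 17 (3R,4E,7R,8E,12E)-3-hydroxy-15-iodo-5,9,13-trimethylpentadeca-1,4,8,12-tetraen-7-yl acetate; 19 2-[(phenylsulfonyl)methyl]prop-2-enoic acid
Product: 20 (3R,4E,7R,8E,12E)-7-acetoxy-15-iodo-5,9,13-trimethylpentadeca-1,4,8,12-tetraen-3-yl 2-[(phenylsulfonyl)methyl]prop-2-enoate
Conditions: DCC (1.3 equiv), DMAP (5 mol %), CH2Cl2, 0 °C
Reagents that add atoms: none
Why: Steglich esterification acylates the bis-allylic alcohol on oxygen with retention at the carbinol carbon.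

**Step 15**
Reactants: 20 (3R,4E,7R,8E,12E)-7-acetoxy-15-iodo-5,9,13-trimethylpentadeca-1,4,8,12-tetraen-3-yl 2-[(phenylsulfonyl)methyl]prop-2-enoate
Product: 21 (1E,4R,5E,9E)-12-iodo-2,6,10-trimethyl-1-{(2S)-5-oxo-4-[(phenylsulfonyl)methyl]-2,5-dihydrofuran-2-yl}dodeca-1,5,9-trien-4-yl acetate
Conditions: second-generation Grubbs catalyst [RuCl2(=CHPh)(H2IMes)(PCy3)] (10 mol %), CH2Cl2, 5 mM, 40 °C
Reagents that add atoms: none
Why: Ring-closing metathesis: the catalyst should load on the monosubstituted vinyl group and close the five-membered ring onto the 1,1-disubstituted acrylate, which the trisubstituted olefins are too hindered to rival; the CH–O stereocenter is untouched (the descriptor changes from R to S only because the ring carbon now outranks the side chain).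

**Step 16**
Reactants: 21 (1E,4R,5E,9E)-12-iodo-2,6,10-trimethyl-1-{(2S)-5-oxo-4-[(phenylsulfonyl)methyl]-2,5-dihydrofuran-2-yl}dodeca-1,5,9-trien-4-yl acetate
Product: 24 (3aR,6E,10E,12R,14E,15aS)-6,10,14-trimethyl-3-methylidene-2-oxo-2,3,3a,4,5,8,9,12,13,15a-decahydrocyclotetradeca[b]furan-12-yl acetate, via primary alkyl radical 22 (not isolated), via lactone alpha-radical 23 (not isolated)
Conditions: Bu3SnSnBu3 (1.5 equiv), hν (sunlamp, Pyrex), degassed t-BuOH, 0.2 mM, 60 °C
Reagents that add atoms: none
Why: Proposed new method: photolysis of the ditin gives Bu3Sn radicals that abstract iodine from 21; the primary radical 22 should add in a 14-exo-trig sense to the butenolide beta-carbon (C3a), which is favoured both by polarity (nucleophilic alkyl radical, electron-poor olefin) and as the gamma-terminus of the allyl sulfone, and the tertiary alpha-lactone radical 23 then expels PhSO2 by beta-scission, moving the double bond out of the ring as the C3 methylene, while the sulfonyl radical is taken up by the ditin and returns Bu3Sn to the chain. The closest known reaction types are the intermolecular SH2' allylation of alkyl iodides with 2-(sulfonylmethyl)acrylates under ditin and light and the tin-mediated 14-membered radical macrocyclisation onto enones and enoates; their combination on a beta-substituted butenolide is not known. Only the 14-membered carbocycle is closed (14-exo-trig, the lactone ring being already in place), and since no hydrogen donor is present the slowly cyclising radical cannot be reduced before it closes. The new stereocenter C3a is controlled by the adjacent C15a–O stereocenter: the chain should enter the butenolide face anti to the C15a alkenyl substituent, giving the trans ring fusion (3aR with 15aS). The step needs ring closure to beat intermolecular addition, above all addition of 22 to the alpha-methylene lactone already formed; the 0.2 mM concentration, the three E-trisubstituted olefins (few free rotors) and a non-aromatic solvent that donates hydrogen poorly are meant to secure this.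

**Compound list**

1 | geranyl acetate, (2E)-3,7-dimethylocta-2,6-dien-1-yl acetate | CC(=O)OC/C=C(\C)CCC=C(C)C | starting material
2 | (2E,6E)-8-hydroxy-3,7-dimethylocta-2,6-dien-1-yl acetate | CC(=O)OC/C=C(\C)CC/C=C(\C)CO | intermediate
3 | (2E,6E)-8-bromo-3,7-dimethylocta-2,6-dien-1-yl acetate | CC(=O)OC/C=C(\C)CC/C=C(\C)CBr | intermediate
4 | (2E,6E)-9-[isopropoxy(dimethyl)silyl]-3,7-dimethylnona-2,6-dien-1-yl acetate (not isolated) | CC(=O)OC/C=C(\C)CC/C=C(\C)CC[Si](C)(C)OC(C)C | intermediate
5 | (2E,6E)-9-hydroxy-3,7-dimethylnona-2,6-dien-1-yl acetate (not isolated) | CC(=O)OC/C=C(\C)CC/C=C(\C)CCO | intermediate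
6 | (2E,6E)-3,7-dimethylnona-2,6-diene-1,9-diol | OC/C=C(\C)CC/C=C(\C)CCO | intermediate
7 | (2E,6E)-9-hydroxy-3,7-dimethylnona-2,6-dienal | O=C/C=C(\C)CC/C=C(\C)CCO | intermediate
8 | (3E,7E)-4,8-dimethyl-9-oxonona-3,7-dien-1-yl methanesulfonate (not isolated) | O=C/C=C(\C)CC/C=C(\C)CCOS(C)(=O)=O | intermediate
9 | (2E,6E)-9-bromo-3,7-dimethylnona-2,6-dienal | O=C/C=C(\C)CC/C=C(\C)CCBr | intermediate
10 | methyl 3-methylbut-2-enoate | COC(=O)C=C(C)C | starting material
11 | tert-butyl[(1-methoxy-3-methylbuta-1,3-dien-1-yl)oxy]dimethylsilane | C=C(C)C=C(OC)O[Si](C)(C)C(C)(C)C | intermediate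
12 | methyl (2E,5R,6E,10E)-13-bromo-5-hydroxy-3,7,11-trimethyltrideca-2,6,10-trienoate | COC(=O)/C=C(\C)C[C@@H](O)/C=C(\C)CC/C=C(\C)CCBr | intermediate
13 | (2E,5R,6E,10E)-13-bromo-3,7,11-trimethyltrideca-2,6,10-triene-1,5-diol | OC/C=C(\C)C[C@@H](O)/C=C(\C)CC/C=C(\C)CCBr | intermediate
14 | (2E,5R,6E,10E)-13-bromo-5-hydroxy-3,7,11-trimethyltrideca-2,6,10-trienal | O=C/C=C(\C)C[C@@H](O)/C=C(\C)CC/C=C(\C)CCBr | intermediate
15 | (2E,5R,6E,10E)-13-bromo-3,7,11-trimethyl-1-oxotrideca-2,6,10-trien-5-yl acetate | O=C/C=C(\C)C[C@@H](OC(C)=O)/C=C(\C)CC/C=C(\C)CCBr | intermediate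
16 | (3R,4E,7R,8E,12E)-15-bromo-3-hydroxy-5,9,13-trimethylpentadeca-1,4,8,12-tetraen-7-yl acetate | C=C[C@@H](O)/C=C(\C)C[C@@H](OC(C)=O)/C=C(\C)CC/C=C(\C)CCBr | intermediate
17 | (3R,4E,7R,8E,12E)-3-hydroxy-15-iodo-5,9,13-trimethylpentadeca-1,4,8,12-tetraen-7-yl acetate | C=C[C@@H](O)/C=C(\C)C[C@@H](OC(C)=O)/C=C(\C)CC/C=C(\C)CCI | intermediate
18 | 2-(bromomethyl)prop-2-enoic acid | C=C(CBr)C(=O)O | starting material
19 | 2-[(phenylsulfonyl)methyl]prop-2-enoic acid | C=C(CS(=O)(=O)c1ccccc1)C(=O)O | intermediate
20 | (3R,4E,7R,8E,12E)-7-acetoxy-15-iodo-5,9,13-trimethylpentadeca-1,4,8,12-tetraen-3-yl 2-[(phenylsulfonyl)methyl]prop-2-enoate | C=C[C@@H](OC(=O)C(=C)CS(=O)(=O)c1ccccc1)/C=C(\C)C[C@@H](OC(C)=O)/C=C(\C)CC/C=C(\C)CCI | intermediate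
21 | (1E,4R,5E,9E)-12-iodo-2,6,10-trimethyl-1-{(2S)-5-oxo-4-[(phenylsulfonyl)methyl]-2,5-dihydrofuran-2-yl}dodeca-1,5,9-trien-4-yl acetate | O=C1O[C@@H](/C=C(\C)C[C@@H](OC(C)=O)/C=C(\C)CC/C=C(\C)CCI)C=C1CS(=O)(=O)c1ccccc1 | intermediate
22 | primary alkyl radical: 21 with the iodine atom removed, radical at the terminal CH2 (not isolated) | O=C1O[C@@H](/C=C(\C)C[C@@H](OC(C)=O)/C=C(\C)CC/C=C(\C)C[CH2])C=C1CS(=O)(=O)c1ccccc1 | intermediate
23 | lactone alpha-radical: trans-fused 14-membered ring closed, radical at C3 bearing the CH2SO2Ph group (not isolated) | O=S(=O)(C[C]1C(=O)O[C@H]2/C=C(\C)C[C@@H](OC(C)=O)/C=C(\C)CC/C=C(\C)CC[C@H]12)c1ccccc1 | intermediate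
24 | (3aR,6E,10E,12R,14E,15aS)-6,10,14-trimethyl-3-methylidene-2-oxo-2,3,3a,4,5,8,9,12,13,15a-decahydrocyclotetradeca[b]furan-12-yl acetate (trans-fused alpha-methylene lactone) | C=C1C(=O)O[C@H]2/C=C(\C)C[C@@H](OC(C)=O)/C=C(\C)CC/C=C(\C)CC[C@H]12 | target

**Step count and risks**

Total: 16 steps. Longest linear sequence: 14 steps (steps 1–5, 7–12, 14–16); steps 6 and 13 prepare the two side components.

Most likely to fail:

Step 16 (labelled step). The radical may be lost before it closes the ring: ring closure onto a beta-substituted butenolide carbon is slow, and the alpha-methylene lactone being formed is a better radical trap than the starting butenolide, so oligomerisation can overtake cyclisation; sulfonyl-radical-induced 1,3-shift of the allyl sulfone or E/Z scrambling is a second hazard. Fallback: the methylene is introduced after the ring closure instead of during it. From 17, acylation with acryloyl chloride and i-Pr2NEt should give (3R,4E,7R,8E,12E)-7-acetoxy-15-iodo-5,9,13-trimethylpentadeca-1,4,8,12-tetraen-3-yl prop-2-enoate F1, and ring-closing metathesis with [RuCl2(=CHPh)(H2IMes)(PCy3)] the unsubstituted butenolide (1E,4R,5E,9E)-12-iodo-2,6,10-trimethyl-1-[(2R)-5-oxo-2,5-dihydrofuran-2-yl]dodeca-1,5,9-trien-4-yl acetate F2. Slow addition of Bu3SnH and AIBN to F2 at 1 mM in refluxing benzene (known tin-hydride radical macrocyclisation onto an alpha,beta-unsaturated carbonyl acceptor, Giese type) should close the ring anti to the C15a substituent and give the trans-fused saturated lactone (3aR,6E,10E,12R,14E,15aR)-6,10,14-trimethyl-2-oxo-2,3,3a,4,5,8,9,12,13,15a-decahydrocyclotetradeca[b]furan-12-yl acetate F3, which cannot trap radicals. K2CO3 in MeOH followed by mild acid (to re-close any opened lactone) would remove the acetate to give the hydroxy lactone (3aR,6E,10E,12R,14E,15aR)-12-hydroxy-6,10,14-trimethyl-3a,4,5,8,9,12,13,15a-octahydrocyclotetradeca[b]furan-2(3H)-one F4. LiN(i-Pr)2 (2.2 equiv) and Eschenmoser's salt would give the Mannich base 3-[(dimethylamino)methyl] derivative of F4, F5; MeI its methiodide F6; NaHCO3 the alpha-methylene hydroxy lactone (3aR,6E,10E,12R,14E,15aS)-12-hydroxy-6,10,14-trimethyl-3-methylidene-3a,4,5,8,9,12,13,15a-octahydrocyclotetradeca[b]furan-2(3H)-one F7; and Ac2O/pyridine returns to the route at 24.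

Step 11. Vinyl transfer to the hindered beta,beta-disubstituted enal may be sluggish or show poor facial selectivity, giving a C3-epimeric mixture that cannot be corrected later. Fallback: alkynylation followed by semireduction. From 15, the Me2Zn/ProPhenol-catalysed addition of trimethylsilylacetylene (ligand enantiomer selective for the Re face) should give (3S,4E,7R,8E,12E)-15-bromo-3-hydroxy-5,9,13-trimethyl-1-(trimethylsilyl)pentadeca-4,8,12-trien-1-yn-7-yl acetate F8. Bu4NF buffered with AcOH would give the terminal alkynol (3S,4E,7R,8E,12E)-15-bromo-3-hydroxy-5,9,13-trimethylpentadeca-4,8,12-trien-1-yn-7-yl acetate F9, and Lindlar semihydrogenation (Pd/CaCO3 poisoned with Pb(OAc)2, quinoline, H2) comes back to the route at 16.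

Step 3. The Grignard reagent may attack the acetate, or couple at the gamma-carbon of the allylic bromide (SN2') and give the branched isomer. Fallback: olefination and hydroboration in place of the coupling. From 2, MnO2 should give the enal (2E,6E)-3,7-dimethyl-8-oxoocta-2,6-dien-1-yl acetate F10, and Wittig methylenation (Ph3P=CH2) the triene (2E,6E)-3,7-dimethylnona-2,6,8-trien-1-yl acetate F11. 9-BBN should add anti-Markovnikov to the terminal olefin of the diene to give the borane (2E,6E)-9-(9-borabicyclo[3.3.1]nonan-9-yl)-3,7-dimethylnona-2,6-dien-1-yl acetate F12, and NaOH/H2O2 (which also saponifies the acetate) comes back to the route at 6.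

**Further compounds**

F1 | step 16 | (3R,4E,7R,8E,12E)-7-acetoxy-15-iodo-5,9,13-trimethylpentadeca-1,4,8,12-tetraen-3-yl prop-2-enoate | C=C[C@@H](OC(=O)C=C)/C=C(\C)C[C@@H](OC(C)=O)/C=C(\C)CC/C=C(\C)CCI
F2 | step 16 | (1E,4R,5E,9E)-12-iodo-2,6,10-trimethyl-1-[(2R)-5-oxo-2,5-dihydrofuran-2-yl]dodeca-1,5,9-trien-4-yl acetate | O=C1O[C@@H](/C=C(\C)C[C@@H](OC(C)=O)/C=C(\C)CC/C=C(\C)CCI)C=C1
F3 | step 16 | (3aR,6E,10E,12R,14E,15aR)-6,10,14-trimethyl-2-oxo-2,3,3a,4,5,8,9,12,13,15a-decahydrocyclotetradeca[b]furan-12-yl acetate | C1C(=O)O[C@H]2/C=C(\C)C[C@@H](OC(C)=O)/C=C(\C)CC/C=C(\C)CC[C@H]12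
F4 | step 16 | (3aR,6E,10E,12R,14E,15aR)-12-hydroxy-6,10,14-trimethyl-3a,4,5,8,9,12,13,15a-octahydrocyclotetradeca[b]furan-2(3H)-one | C1C(=O)O[C@H]2/C=C(\C)C[C@@H](O)/C=C(\C)CC/C=C(\C)CC[C@H]12
F5 | step 16 | 3-[(dimethylamino)methyl] derivative of F4 (C3 epimers) | CN(C)CC1C(=O)O[C@H]2/C=C(\C)C[C@@H](O)/C=C(\C)CC/C=C(\C)CC[C@H]12
F6 | step 16 | methiodide of F5, 3-[(trimethylammonio)methyl] lactone iodide | C[N+](C)(C)CC1C(=O)O[C@H]2/C=C(\C)C[C@@H](O)/C=C(\C)CC/C=C(\C)CC[C@H]12.[I-]
F7 | step 16 | (3aR,6E,10E,12R,14E,15aS)-12-hydroxy-6,10,14-trimethyl-3-methylidene-3a,4,5,8,9,12,13,15a-octahydrocyclotetradeca[b]furan-2(3H)-one | C=C1C(=O)O[C@H]2/C=C(\C)C[C@@H](O)/C=C(\C)CC/C=C(\C)CC[C@H]12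
F8 | step 11 | (3S,4E,7R,8E,12E)-15-bromo-3-hydroxy-5,9,13-trimethyl-1-(trimethylsilyl)pentadeca-4,8,12-trien-1-yn-7-yl acetate | C[Si](C)(C)C#C[C@@H](O)/C=C(\C)C[C@@H](OC(C)=O)/C=C(\C)CC/C=C(\C)CCBr
F9 | step 11 | (3S,4E,7R,8E,12E)-15-bromo-3-hydroxy-5,9,13-trimethylpentadeca-4,8,12-trien-1-yn-7-yl acetate | C#C[C@@H](O)/C=C(\C)C[C@@H](OC(C)=O)/C=C(\C)CC/C=C(\C)CCBr
F10 | step 3 | (2E,6E)-3,7-dimethyl-8-oxoocta-2,6-dien-1-yl acetate | CC(=O)OC/C=C(\C)CC/C=C(\C)C=O
F11 | step 3 | (2E,6E)-3,7-dimethylnona-2,6,8-trien-1-yl acetate | CC(=O)OC/C=C(\C)CC/C=C(\C)C=C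
F12 | step 3 | (2E,6E)-9-(9-borabicyclo[3.3.1]nonan-9-yl)-3,7-dimethylnona-2,6-dien-1-yl acetate | CC(=O)OC/C=C(\C)CC/C=C(\C)CCB1C2CCCC1CCC2
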